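The readings were generated by integration for an exercise, and the scatter is random.

0.651 mol of product per mol of coupling partner charged: that much the flask had already shown at its last reading, and I called this figure the partner yield φ.

- delta: substrate 0.020 M; coupling partner 0.022 M; the very flask that is asked about, followed so far
- flask: substrate 0.020 M; coupling partner 0.0220 M; time 5.0 min
delta run (percent of the substrate charged): time / min: product / % = 0.500: 26.2; 1.00: 43.8; 1.50: 54.9; 2.00: 63.3; 2.50: 67.5; 3.00: 71.6

(each reading ± 1 percentage point)
- west: at 5.0 min take out 90 % of the product then present, then wait 2.5 min
- north-west: change nothing and wait 2.5 min more
- south-west: at 5.0 min add coupling partner, 100 % of the amount charged, then wait 2.5 min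
- east: at 5.0 min add substrate, 50.0 % of the amount charged, then wait 2.5 min
- product taken out counts as made
- the analysis behind the earlier runs scatters by 1 percentage point, standard deviation
- additions bring no volume worth counting
- product, in percent of the substrate first charged, at 5.0 min
- which option adds most product ("none" when 2 percentage points or less is all one gets) (west / north-west / south-west / east / none)
- product present, with what was taken out counted in, in percent of the substrate first charged, after north-west
- product present, with what was taken out counted in, in percent of the substrate first charged, after south-west

I bracketed the product at 5.0 min. From above stood the full substrate charge, 100 %; from below stood the last reading, 71.6 %, give or take 1 percentage point. To tighten the top, I compared gains over successive stretches of equal length and let them go on shrinking by the same ratio: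

gain from 1.00 min to 2.00 min: h = 20 points
gain from 2.00 min to 3.00 min: g = 8.3 points
ceiling: C = 71.6 % + g·g/(h − g) = 77.8 %

So I expected between 71.6 % and 77.8 %; the upper figure was an estimate from scattered readings and no strict bound. The last reading left 0.005680 M of substrate. If the partner was what stopped the curve, fresh partner at φ would make 0.01432 M, which is more than that, so I chose south-west.

The forecast gave 81.9 % now, 88.1 % after north-west and 98 % after south-west, and it chose east, holding that “The run gives no sign of stalling”. Its 81.9 % lay above my ceiling.

The flask gave 72.0 %, 72.0 % after north-west and 100 % after south-west, so the best option was south-west, with a gain of 28 points.

    substrate + coupling partner → product, rate k1*[substrate]^0.5*[coupling partner]^0.5 (k = 0.0103 s⁻¹)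
    coupling partner → decomposed reagent (k = 0.00660 s⁻¹)

At 5.00 min the flask held 0 % of its coupling partner and 28.0 % of its substrate, so the partner was the limiting reagent, and decomposed reagent stood at 0.00760 M. In a neighbour flask with 0.012 M of substrate, φ promised 119 % of that charge, above the full charge, and that flask gave 97.9 %. The first flask had come to rest: a later hour changed nothing. At ten times the time, 50.0 min, it still held 72.0 % of product.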